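The runs are calculated for an exercise; noise was put on by code.

Our unit is one mole of G, the limiting reagent of this flask, charged at 0.530 M, less than the 1.06 M of Q and L together, and we keep a ledger of where each such mole goes.

| setting | Friday's | Tuesday's | flask |
|---|---|---|---|
| Q | 0.27 M | 0.40 M | 0.53 M |
| L | 0.27 M | 0.40 M | 0.53 M |
| G | 0.53 M | 0.53 M | 0.530 M |
| Z | 0.85 mM | 0.85 mM | 0.85 mM |
| remark | run made earlier | run made earlier |  |
| time |  |  | 10 min |

| run | time / min | X / % | Q / % |
|---|---|---|---|
| Friday's | 0.667 | 0.6 | 50.5 |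
| Friday's | 2.00 | 2.8 | 47.2 |
| Friday's | 3.00 | 5.0 | 43.6 |
| Friday's | 5.00 | 9.1 | 38.9 |
| Friday's | 8.00 | 13.6 | 36.6 |
| Friday's | 10.0 | 12.6 | 33.3 |
| Friday's | 12.0 | 16.3 | 30.0 |
| Tuesday's | 1.50 | 2.1 | 45.4 |
| Tuesday's | 3.00 | 6.1 | 44.6 |
| Tuesday's | 5.00 | 9.0 | 39.8 |
| Tuesday's | 6.00 | 8.1 | 38.0 |
| Tuesday's | 8.00 | 12.4 | 38.7 |
| Tuesday's | 10.0 | 15.2 | 34.6 |
| Tuesday's | 12.0 | 14.4 | 32.3 |

(scatter of a reading: 1 percentage point)

* amount of X in percent of the Q and L together charged, at 1.0 min, 4.0 min and 10 min

- Z is single-handed; Q and L are mirror images of each other, charged as a racemate, each of them at the stated concentration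

The first entry books one mole of G against each mole of Q lost, which is our assumption, since no run read G or L. Friday's Q fell to 30.0% at 12.0 min, debiting 0.108 M of G, and Tuesday's fell to 32.3%, debiting 0.142 M. We replace the falling [G] by its mean, 0.476 M on Friday and 0.459 M on Tuesday, which makes each run a pseudo-first-order decay of Q. The logarithm of the fall in [Q], divided by time and mean [G], then reads 0.0894 M⁻¹ min⁻¹ and 0.0793 M⁻¹ min⁻¹. Their average, 0.0844 M⁻¹ min⁻¹, is κ, the loss constant of Q per unit of [G] at 0.85 mM of Z.

In this flask Q and G start equal, so the ledger keeps [Q] equal to [G], and the reciprocal of [Q] grows by κ each minute. By our reckoning Q loses 15.4% of the Q and L charged by 10 min. Putting the mean [G] of 0.448 M back into the logarithmic form gives an exponent of 0.378 against 0.370, an error smaller than the spread between the two readings of κ.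

The second entry is Q lost but not seen as X. At 10 min this gap reads 4.1 percentage points on Friday and 0.2 points on Tuesday, and we carry their average, 2.2 points, which has a scatter near 1 point. Our books close with X at 13.3% at 10 min. The forecast, holding that “the reaction is essentially first order in substrate”, gives 1.1%, 7.1% and 13.7%, its last figure above ours by 0.4 points.

The flask gives 2.16%, 7.28% and 13.5%, so the forecast stands.

    X ⇌ E (k = 3.70 × 10⁻⁴ s⁻¹)
    Z ⇌ D (K = 0.350, k = 1.90 × 10⁻⁴ s⁻¹)
    G + Z + Q → Z + X (k = 1.70 M⁻² s⁻¹)
    G + Z + L → Z + E (k = 0.0330 M⁻² s⁻¹)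

In this flask at 10.0 min, each step taken net, X is made 3.90 times faster than it is used up, while 1.96% stands as E. Taking half κ for half the Z, Q loses 9.14% by 10 min, and half the gap leaves 8.04% of X, where the flask with half the Z gives 8.04%.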